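A steady pace is impossible in alder, the flask asked about, in which E and J meet dissolving solid Q under catalyst D and give Z.

all flasks: E 0.25 M; temperature 70 °C
- alder: J 1 equiv; Q 1.2 equiv; D 5.4 mol%; the very flask that is asked about, followed so far
- birch: J 1 equiv; Q 1.2 equiv; D 3.6 mol%; run made earlier
- flask: J 1.00 equiv; Q 1.20 equiv; D 5.4 mol%; time 25 h

| run | time / min | Z / % |
|---|---|---|
| alder | 120 | 32.8 |
| alder | 240 | 38.8 |
| alder | 360 | 41.0 |
| alder | 480 | 44.2 |
| alder | 600 | 45.1 |
| alder | 720 | 46.6 |
| alder | 900 | 46.7 |
| birch | 6.00 | 2.0 |
| birch | 10.0 | 3.5 |
| birch | 15.0 | 5.2 |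
| birch | 25.0 | 9.3 |
| birch | 30.0 | 11.7 |
| birch | 50.0 | 16.9 |
| birch | 80.0 | 24.0 |

(readings scatter by 0.5 percentage points)

- Z, in percent of the E first charged, at 25 h
- what to do for the largest gain in Z; "none" if nothing gains more than 2 percentage points (Saturday's / Thursday's / Sunday's / Monday's / none)
- Z present, with what was taken out counted in, in percent of the E first charged, after Thursday's
- Z present, with what was taken out counted in, in percent of the E first charged, after Monday's

- Saturday's: change nothing and wait 8.0 h more
- Thursday's: at 25 h add D, 100% of the amount charged, then wait 8.0 h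
- Sunday's: at 25 h take out 90% of the Z then present, then wait 8.0 h
- Monday's: at 25 h raise the temperature by 20 K, then wait 8.0 h

- Q is a solid; its amount is given per volume of the solution
- Z that was removed still counts
- at the start none of Q is in solution
- the earlier runs do not show what temperature does; that part of a forecast is a guess
- additions bring no volume worth counting

Take r as Z divided by the part of E not yet turned into Z. Birch climbs in r nearly in step with time, at 0.00395 min⁻¹ by its last reading. Scaled up by the loading, that pace puts alder at r = 5.33 at 900 min, but alder reads 0.876, far less than that. So the pace in alder falls as the flask runs, and these readings do not tell which factor of the rate falls.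

A rate falling as one over time adds the same r for each doubling of time, and alder comes close to this. From 0.488 at 120 min, r rises 0.152 per doubling up to 480 min. Over the whole run the doubling gain, kept as 0.134, is the rise of r per doubling of time.

Frozen, it gives alder r = 0.975 at 25 h, so Z = 49.4%. Saturday's wait then adds 0.0535 to r, which is 1.3 percentage points of Z, less than the margin of 2 points.

The forecast says 47% at 25 h, lower than this reckoning. It chooses Thursday's, on the ground “Fresh D should roughly repeat” the first gain, with 60.5% after it and 48% after Monday's.

The flask gives 49.2%. The best option is Thursday's, which brings 5.2 points and ends at 54.4%; Monday's ends at 51.5%.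

    E + G + D → D + Z (k = 3.00 L² mol⁻² min⁻¹, Ea = 67.0 kJ mol⁻¹)
    J + G + D → D + L (k = 3.50 L² mol⁻² min⁻¹, Ea = 45.0 kJ mol⁻¹)
    2 D → X (k = 0.870 L mol⁻¹ min⁻¹, Ea = 69.0 kJ mol⁻¹)
    Q ⇌ G, rate k4*(cs4 - [G]) while solid is left; crystals form when [G] > cs4 (solubility = 0.230 M, k = 0.210 min⁻¹)
    (constants at 70 °C)

Saturday's brings 0.89 points in alder, against the 1.3 points reckoned from the doubling gain. Thursday's raises r by 0.224, the worth of 1.67 doublings, and the forecast stood at 60.5%. [G], a factor in both rate terms, is 0.0403 M at 1500 min, against 0.114 M at 150 min. For the neighbour with 2.00 equiv of Q, r scaled by the charge is 1.62, so Z = 61.8%. That neighbour holds D at 2.76%, as alder does, and reads 70.1% at 1500 min.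

The readings were computed with made-up constants; the scatter is artificial.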